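The bicyclo[3.3.1]nonane-2,4,9-trione is cut at C5–C9 and C1–C8 (plus C2–C3). This frees the symmetric C2–C1–C9 unit as prenylmalonyl dichloride. The partner is a monocyclic dihydropyran. In it the oxygen on C4 is tied to the gem-dimethyl carbon C8, and C3–C4–C5 is a silyl dienol ether already carrying the aroyl, geranyl and C7-prenyl groups. One operation acylates C5 and C3 (ring A: C1–C2–C3–C4–C5–C9), then moves C8 from O4 to C1 (ring B: C1–C9–C5–C6–C7–C8). The step exploits the 1,3,5-tricarbonyl pattern of ring A and the tertiary C8 next to C1. The pyran relays C7, taken from (R)-α-terpineol, to C5 and C1.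

Key step: step 13

Remark on numbering: the atom numbers of the target core are used for all precursors. C1 is the prenyl bridgehead, C2 and C4 are the enolised diketone carbons, and C3 is the aroyl-bearing carbon. C5 is the geranyl bridgehead, C6 is CH2, C7 is CH(prenyl), C8 is CMe2 and C9 is the bridging ketone. O4 is the oxygen on C4.
Remark on tautomers: the enolised 2-aroyl-1,3-diketone of 23 and 24 is written as the 4-hydroxy-2-oxo tautomer. The tautomers interconvert freely.
Assumption: (R)-(+)-α-terpineol is taken as commercially available in high enantiomeric purity.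

Step 1
Reactants: 1 (R)-(+)-α-terpineol
Product: 2 (R)-α-terpinyl triethylsilyl ether
Conditions: Et3SiOTf, 2,6-lutidine, CH2Cl2, 0 °C
Reagents that add atoms: triethylsilyl trifluoromethanesulfonate CC[Si](CC)(CC)OS(=O)(=O)C(F)(F)F
Why: Silyl ether protection with the reactive triflate masks the tertiary alcohol (the later C8–O4 bond) for the basic steps, and the chiral-pool stereocentre (later C7) is not touched.

Step 2
Reactants: 2 (R)-α-terpinyl triethylsilyl ether
Product: 3 (3R)-6-oxo-3-[2-(triethylsilyloxy)propan-2-yl]heptanal
Conditions: O3, CH2Cl2, −78 °C; then Me2S, −78 → 23 °C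
Reagents that add atoms: ozone [O-][O+]=O
Why: Ozonolysis with reductive work-up cleaves the only C=C bond into the methyl ketone (C3–C4) and the aldehyde arm that becomes the C7 prenyl group, and the stereocentre is β to the aldehyde and cannot epimerise.

Step 3
Reactants: 3 (3R)-6-oxo-3-[2-(triethylsilyloxy)propan-2-yl]heptanal; 4 isopropyltriphenylphosphonium iodide
Product: 6 (5R)-8-methyl-5-[2-(triethylsilyloxy)propan-2-yl]non-7-en-2-one, via phosphorus ylide 5 (not isolated)
Conditions: 4, n-BuLi, THF, 0 °C; then 3, −78 → 0 °C
Reagents that add atoms: none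
Why: The Wittig olefination with the non-stabilised ylide should be chemoselective for the aldehyde, because forming a tetrasubstituted alkene at the methyl ketone is far slower at low temperature.

Step 4
Reactants: 7 3-hydroxybenzoic acid
Product: 8 tert-butyldimethylsilyl 3-(tert-butyldimethylsilyloxy)benzoate
Conditions: t-BuMe2SiCl (2.2 equiv), imidazole, DMF, 23 °C
Reagents that add atoms: tert-butyldimethylsilyl chloride CC(C)(C)[Si](C)(C)Cl
Why: Standard silylation converts both the phenol and the acid, giving a phenol protecting group that tolerates amide bases, weak acid and anhydrous HCl.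

Step 5
Reactants: 8 tert-butyldimethylsilyl 3-(tert-butyldimethylsilyloxy)benzoate
Product: 9 3-(tert-butyldimethylsilyloxy)benzoyl chloride
Conditions: (COCl)2, DMF (cat.), CH2Cl2, 0 → 23 °C
Reagents that add atoms: oxalyl chloride O=C(Cl)C(=O)Cl
Why: The chloroiminium species from DMF converts the silyl ester directly into the acid chloride under neutral conditions, so the aryl silyl ether should survive.

Step 6
Reactants: 6 (5R)-8-methyl-5-[2-(triethylsilyloxy)propan-2-yl]non-7-en-2-one; 9 3-(tert-butyldimethylsilyloxy)benzoyl chloride
Product: 10 (6R)-1-[3-(tert-butyldimethylsilyloxy)phenyl]-9-methyl-6-[2-(triethylsilyloxy)propan-2-yl]dec-8-ene-1,3-dione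
Conditions: LiN(SiMe3)2 (2.2 equiv), THF, −78 °C; then 9, −78 → 0 °C
Reagents that add atoms: none
Why: This is a crossed Claisen-type C-acylation of the kinetic methyl-side lithium enolate (C3), in which the second equivalent of base deprotonates the 1,3-diketone as it forms and so protects it from further acylation.

Step 7
Reactants: 10 (6R)-1-[3-(tert-butyldimethylsilyloxy)phenyl]-9-methyl-6-[2-(triethylsilyloxy)propan-2-yl]dec-8-ene-1,3-dione; 11 geranyl bromide
Product: 12 (6S)-1-[3-(tert-butyldimethylsilyloxy)phenyl]-4-[(2E)-3,7-dimethylocta-2,6-dienyl]-9-methyl-6-[2-(triethylsilyloxy)propan-2-yl]dec-8-ene-1,3-dione (both epimers at C5)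
Conditions: LiN(i-Pr)2 (2.2 equiv), THF, −78 → 0 °C; then 11, −78 → 0 °C
Reagents that add atoms: none
Why: In this γ-alkylation of a 1,3-diketone dianion only C5 carries γ-hydrogens and it is the more reactive carbanion, SN2 at the primary allylic bromide keeps the E-alkene, and the unselective C5 centre is erased in step 9 (the C7 descriptor changes from R to S by priority only).

Step 8
Reactants: 12 C5-geranylated diketone
Product: 14 vinylogous ester 2-[(5S)-3-geranyl-6,6-dimethyl-5-prenyloxan-2-ylidene]-1-[3-(tert-butyldimethylsilyloxy)phenyl]ethanone (both C5 epimers), via hydroxy diketone 13 (not isolated)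
Conditions: PPTS (0.3 equiv), MeOH, 40 °C; then PhH, 4 Å MS, 60 °C
Reagents that add atoms: none
Why: Acid-catalysed desilylation followed by cyclodehydration (hemiketal at C4, loss of water) should give the aroyl-conjugated vinylogous ester with the O4–C8 bond, and the weak acid spares the trisubstituted alkenes and the aryl silyl ether.

Step 9
Reactants: 14 vinylogous ester
Product: 15 silyl dienol ether (3S)-6-{2-[3-(tert-butyldimethylsilyloxy)phenyl]-2-(tert-butyldimethylsilyloxy)ethenyl}-5-geranyl-2,2-dimethyl-3-prenyl-3,4-dihydro-2H-pyran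
Conditions: t-BuMe2SiOTf (1.3 equiv), Et3N (3 equiv), CH2Cl2, −78 → 0 °C; used crude
Reagents that add atoms: tert-butyldimethylsilyl trifluoromethanesulfonate CC(C)(C)[Si](C)(C)OS(=O)(=O)C(F)(F)F
Why: In this soft enolisation to a 1-silyloxy-3-alkoxydiene the aroyl oxygen is silylated and the excess amine removes the only acidic proton of the resulting cation (C5–H), which moves the double bond into the ring (C4=C5).

Step 10
Reactants: 16 dimethyl malonate; 17 prenyl bromide
Product: 18 dimethyl 2-(3-methylbut-2-enyl)malonate
Conditions: NaH, THF, 0 → 23 °C (16 in slight excess)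
Reagents that add atoms: none
Why: The malonic ester alkylation proceeds by SN2 at the primary allylic bromide, and excess malonate suppresses dialkylation.

Step 11
Reactants: 18 dimethyl 2-(3-methylbut-2-enyl)malonate
Product: 19 2-(3-methylbut-2-enyl)malonic acid
Conditions: KOH, MeOH/H2O, 23 °C; then cold aq. HCl to pH 2
Reagents that add atoms: potassium hydroxide [K+].[OH-]
Why: Saponification of both esters is followed by cold acidification, which avoids decarboxylation of the malonic acid.

Step 12
Reactants: 19 2-(3-methylbut-2-enyl)malonic acid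
Product: 20 2-(3-methylbut-2-enyl)malonyl dichloride
Conditions: (COCl)2 (2.3 equiv), DMF (cat.), CH2Cl2, 0 → 23 °C; volatiles removed in vacuo, used at once
Reagents that add atoms: oxalyl chloride O=C(Cl)C(=O)Cl
Why: Acid chloride formation with oxalyl chloride runs cold and dilute, so HCl escapes as gas and should not add to the prenyl double bond.

Step 13
Reactants: 15 silyl dienol ether; 20 2-(3-methylbut-2-enyl)malonyl dichloride
Product: 23 (1S,5S,7S)-configured tert-butyldimethylsilyl ether of the target, via keto acid chloride 21 (not isolated), via pyrano-fused dienone 22 (not isolated)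
Conditions: 20 (1.05 equiv), CH2Cl2 (0.02 M), −78 °C, 1 h; then closed flask, slowly to 23 °C, 12 h
Reagents that add atoms: none
Why: Proposed new method: the diene terminus C5 of 15 attacks one acyl chloride of the constitutionally symmetric 20 (C5–C9 bond, chloride removes the silyl group, 21), C3 of the resulting vinylogous ester is then acylated intramolecularly by the second acyl chloride or the acylketene derived from it (ring A, 22), and the HCl set free ionises the tertiary C8–O4 bond of this vinylogous tert-alkyl ester so that the C8 cation is captured by the enol carbon C1 (C8–C1 bond), which opens the pyran and closes ring B. The closest known reactions are the Effenberger cyclisation of enol ethers with malonyl dichloride, the terminal acylation and formal [3+3] cyclisation of 1,3-dioxygenated dienes, and the acid-induced biomimetic cation cyclisation of dearomatised acylphloroglucinols, and what is new is their merger on a cyclic tert-alkyl dienol ether whose O-alkyl group is not lost but migrates from oxygen to carbon. Ring A closes in a 6-(enolendo)-exo-trig mode and ring B in a 6-(enolendo)-exo-tet (SN1) mode, while the dihydropyran ring is cleaved. C5 is set by axial attack on the dihydropyran half-chair anti to the pseudo-equatorial C7 prenyl group, which puts C9 trans to that group and hence the C7 prenyl group endo in the bicycle, and C1 is then fixed by the C6–C7–C8 tether, which reaches only one face of ring A. The step needs C5 before C3 in the first acylation (both oxygen donors push electron density to C5, and the low temperature lets this bimolecular step finish before HCl appears). It also needs C- over O-acylation (O4 is alkylated and the aroyl oxygen would need an eight-membered ring) and C1 over C3 and oxygen in the alkylation (C3 is blocked by the aroyl group, and O-alkylation is reversible under HCl whereas C-alkylation is not).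

Step 14
Reactants: 23 tert-butyldimethylsilyl ether of the target
Product: 24 target CNP0236890.1
Conditions: Bu4NF, AcOH (1:1), THF, 0 °C
Reagents that add atoms: none
Why: Fluoride-induced cleavage of the aryl silyl ether, buffered with acetic acid, should leave the acidic β-triketone, the alkenes and all three stereocentres untouched.

Compound list
1 | (R)-(+)-α-terpineol | CC1=CC[C@@H](CC1)C(C)(C)O | starting material
2 | (R)-α-terpinyl triethylsilyl ether | CC1=CC[C@@H](CC1)C(C)(C)O[Si](CC)(CC)CC | intermediate
3 | (3R)-6-oxo-3-[2-(triethylsilyloxy)propan-2-yl]heptanal | CC(=O)CC[C@H](CC=O)C(C)(C)O[Si](CC)(CC)CC | intermediate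
4 | isopropyltriphenylphosphonium iodide | CC(C)[P+](c1ccccc1)(c1ccccc1)c1ccccc1.[I-] | starting material
5 | isopropylidenetriphenylphosphorane (not isolated) | CC(C)=P(c1ccccc1)(c1ccccc1)c1ccccc1 | intermediate
6 | (5R)-8-methyl-5-[2-(triethylsilyloxy)propan-2-yl]non-7-en-2-one | CC(=O)CC[C@H](CC=C(C)C)C(C)(C)O[Si](CC)(CC)CC | intermediate
7 | 3-hydroxybenzoic acid | OC(=O)c1cccc(O)c1 | starting material
8 | tert-butyldimethylsilyl 3-(tert-butyldimethylsilyloxy)benzoate | CC(C)(C)[Si](C)(C)OC(=O)c1cccc(O[Si](C)(C)C(C)(C)C)c1 | intermediate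
9 | 3-(tert-butyldimethylsilyloxy)benzoyl chloride | ClC(=O)c1cccc(O[Si](C)(C)C(C)(C)C)c1 | intermediate
10 | (6R)-1-aryl-1,3-diketone (C3–C8 chain, C7 prenyl, C8 OSiEt3) | O=C(CC(=O)CC[C@H](CC=C(C)C)C(C)(C)O[Si](CC)(CC)CC)c1cccc(O[Si](C)(C)C(C)(C)C)c1 | intermediate
11 | geranyl bromide, (2E)-1-bromo-3,7-dimethylocta-2,6-diene | BrC/C=C(\C)CCC=C(C)C | starting material
12 | C5-geranylated diketone, 7S, both C5 epimers | O=C(CC(=O)C(C/C=C(\C)CCC=C(C)C)C[C@H](CC=C(C)C)C(C)(C)O[Si](CC)(CC)CC)c1cccc(O[Si](C)(C)C(C)(C)C)c1 | intermediate
13 | hydroxy diketone, 7S, both C5 epimers (not isolated) | O=C(CC(=O)C(C/C=C(\C)CCC=C(C)C)C[C@H](CC=C(C)C)C(C)(C)O)c1cccc(O[Si](C)(C)C(C)(C)C)c1 | intermediate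
14 | vinylogous ester (oxan-2-ylidene aryl ketone), 7S, both C5 epimers, exocyclic alkene geometry not defined | O=C(C=C1OC(C)(C)[C@@H](CC=C(C)C)CC1C/C=C(\C)CCC=C(C)C)c2cccc(O[Si](C)(C)C(C)(C)C)c2 | intermediate
15 | silyl dienol ether (3,4-dihydro-2H-pyran), 7S | CC(C)(C)[Si](C)(C)OC(=CC1=C(C/C=C(\C)CCC=C(C)C)C[C@H](CC=C(C)C)C(C)(C)O1)c2cccc(O[Si](C)(C)C(C)(C)C)c2 | intermediate
16 | dimethyl malonate | COC(=O)CC(=O)OC | starting material
17 | prenyl bromide, 1-bromo-3-methylbut-2-ene | CC(C)=CCBr | starting material
18 | dimethyl 2-(3-methylbut-2-enyl)malonate | COC(=O)C(CC=C(C)C)C(=O)OC | intermediate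
19 | 2-(3-methylbut-2-enyl)malonic acid | OC(=O)C(CC=C(C)C)C(=O)O | intermediate
20 | 2-(3-methylbut-2-enyl)malonyl dichloride | ClC(=O)C(CC=C(C)C)C(Cl)=O | intermediate
21 | keto acid chloride, 5S,7S, C1 epimers (not isolated) | O=C(C=C1OC(C)(C)[C@@H](CC=C(C)C)C[C@]1(C/C=C(\C)CCC=C(C)C)C(=O)C(CC=C(C)C)C(Cl)=O)c2cccc(O[Si](C)(C)C(C)(C)C)c2 | intermediate
22 | pyrano-fused dienone (O4–C8 bridged dearomatised acylphloroglucinol), 5S,7S (not isolated) | CC(C)=CCC/C(C)=C/C[C@]12C[C@H](CC=C(C)C)C(C)(C)OC1=C(C(=O)c3cccc(O[Si](C)(C)C(C)(C)C)c3)C(O)=C(CC=C(C)C)C2=O | intermediate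
23 | tert-butyldimethylsilyl ether of the target, 1S,5S,7S | CC(C)=CCC/C(C)=C/C[C@]12C[C@H](CC=C(C)C)C(C)(C)[C@](CC=C(C)C)(C(=O)C(C(=O)c3cccc(O[Si](C)(C)C(C)(C)C)c3)=C1O)C2=O | intermediate
24 | CNP0236890.1, 1S,5S,7S | CC(C)=CCC/C(C)=C/C[C@]12C[C@H](CC=C(C)C)C(C)(C)[C@](CC=C(C)C)(C(=O)C(C(=O)c3cccc(O)c3)=C1O)C2=O | target

Total step count: 14. Longest linear sequence: 9 steps (1, 2, 3, 6, 7, 8, 9, 13, 14).

Steps most likely to fail

Step 13. Several processes may go wrong:
- The first acylation may occur at C3 instead of C5, followed by O-acylation through the aroyl oxygen.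
- Attack may occur on the wrong face of the dihydropyran.
- The cascade may stall at the O-bridged stage.
- The C8 cation may undergo elimination or be captured by the geranyl double bond.
- HCl may add to the side-chain alkenes.

The fallback uses known reactions and makes the two bonds in separate steps. It sets out from 12. The magnesium enolate of 12 (MgCl2, pyridine, CH2Cl2) is C-acylated at C3 with commercial methyl 3-chloro-3-oxopropanoate to the tetracarbonyl ester F1. NaH in THF closes C5–C9 by a Claisen (Dieckmann-type) condensation to the dearomatised acylphloroglucinol F2. Aqueous KOH and 17 prenylate C1 to the prenylated trione F3. Formic acid at room temperature then removes the triethylsilyl group, ionises C8 and closes C8–C1 in the known biomimetic cation cyclisation. The sequence comes back to the route at 23. C5 is formed without control in this variant, so 23 has to be separated from its diastereomer.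

Step 9. The tertiary alkyl group may be lost from the O-silylated oxocarbenium ion before deprotonation, which would open the pyran. The sensitive diene may also hydrolyse. The fallback leaves the cationic manifold for an anionic one and sets out from 14. KN(SiMe3)2 in THF at −78 °C removes the γ-proton at C5 to give the potassium dienolate F4. This is O-silylated with t-BuMe2SiCl, and the route is rejoined at 15.

Step 6. The enolate may undergo O-acylation or double acylation, and proton exchange may erode the methyl-side selectivity. The fallback replaces acylation by aldol addition and oxidation and sets out from 6. The kinetic lithium enolate (LiN(i-Pr)2, THF, −78 °C) adds to commercial 3-(tert-butyldimethylsilyloxy)benzaldehyde to give the β-hydroxy ketone F5. Oxidation with Dess–Martin periodinane comes back to the route at 10.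

Further compounds
F1 | step 13 | tetracarbonyl ester (C3-malonylated 12) | COC(=O)CC(=O)C(C(=O)c1cccc(O[Si](C)(C)C(C)(C)C)c1)C(=O)C(C/C=C(\C)CCC=C(C)C)C[C@H](CC=C(C)C)C(C)(C)O[Si](CC)(CC)CC
F2 | step 13 | dearomatised acylphloroglucinol, C1 unsubstituted, both C5 epimers | CC(C)=CCC/C(C)=C/CC1(C[C@H](CC=C(C)C)C(C)(C)O[Si](CC)(CC)CC)C(=O)C=C(O)C(C(=O)c2cccc(O[Si](C)(C)C(C)(C)C)c2)=C1O
F3 | step 13 | prenylated trione, both C5 epimers | CC(C)=CCC/C(C)=C/CC1(C[C@H](CC=C(C)C)C(C)(C)O[Si](CC)(CC)CC)C(=O)C(CC=C(C)C)=C(O)C(C(=O)c2cccc(O[Si](C)(C)C(C)(C)C)c2)=C1O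
F4 | step 9 | potassium dienolate of 14 | [K+].[O-]C(=CC1=C(C/C=C(\C)CCC=C(C)C)C[C@H](CC=C(C)C)C(C)(C)O1)c2cccc(O[Si](C)(C)C(C)(C)C)c2
F5 | step 6 | β-hydroxy ketone (aldol adduct of 6) | OC(CC(=O)CC[C@H](CC=C(C)C)C(C)(C)O[Si](CC)(CC)CC)c1cccc(O[Si](C)(C)C(C)(C)C)c1
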